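## The problem

The target (12) is an achiral C30 bis(dihydrochalcone). Two identical 2,4-dihydroxyphenyl ketones (rings C and D) are each joined through a CH2CH2 chain to one ring of an unsymmetrical diaryl ether; ring A is 1,4-disubstituted, and ring B carries a free hydroxyl ortho to the ether oxygen and its side chain para to it. There is no stereocentre, so nothing has to be relayed or controlled in space, and every difficulty is one of regiochemistry and chemoselectivity. Neither ring of the diaryl ether has an activating group in conjugation, so the ether cannot be closed by nucleophilic aromatic substitution on the finished skeleton, and the two ring-B oxygens must be told apart when it is made. The two aryl–carbonyl bonds are the second difficulty: electrophilic acylation of a resorcinol by a 3-arylpropanoic acid derivative would have to outrun attack on the electron-rich rings A and B, in particular closure of the acylium ion onto its own ring to a 1-indanone. Five phenols, two enolisable ketones and two electron-rich benzylic methylenes make the final compound sensitive to base, air and strong oxidants, so the hydroxyls should be uncovered only in the last step. The enabling feature is that each of rings C and D, with its acyl-bearing carbon C1′, its ortho oxygen on C2′ and its para oxygen on C4′, is the dehydrogenated form of a 6-acyl-3-alkoxycyclohex-2-en-1-one (C6, the C1 oxygen and the C3 oxygen). The aryl ketone can therefore be made by acylating an sp3 carbon of a partly saturated ring, and because the unit occurs twice, both can be made in one operation.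

## Retrosynthesis

**12 ⇒ 11.** The three O–alkyl bonds are cut last: the para oxygens of rings C and D are carried as ethyl ethers and the ring-B oxygen as a methyl ether, giving 11. The two ortho hydroxyls stay free because they are chelated to the ketones and harmless. The precursor has three phenols fewer and is stable to air and chromatography. The forward step is a single global dealkylation by a boron trihalide that must leave the diaryl ether untouched, which it should, since that ether has no sp3 carbon to attack.

**11 ⇒ 10.** Two hydrogens are added back to each of rings C and D, across C5′–C6′ of the arene, giving the bis(6-acyl-3-ethoxycyclohex-2-en-1-one) 10, drawn as its chelated enol. This is a change of oxidation level, not a skeletal cut, and it is what turns the aryl ketone problem into an enolate problem. The forward reaction asks a quinone oxidant to aromatise two already conjugated dienol rings without touching the benzylic and α-keto methylenes of the arms. The large gain in aromatic stabilisation should make the rings by far the most reactive hydride donors in the molecule.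

**10 ⇒ 7 + two of 8 (through 9).** Both bonds between a ketone carbonyl and ring carbon C6 are cut, giving the bis(N-acylbenzotriazole) 7 and two molecules of the vinylogous ester 8, each used as its kinetic lithium enolate 9. Three neighbouring cuts were weighed.
- Friedel–Crafts acylation of a resorcinol ether by the diacid 4 makes the same bond, but sets three electron-rich arenes in competition and invites indanone formation.
- Addition of a 2,4-dialkoxyphenyl-metal reagent to an amide of 4 is workable, but it delivers both oxygens of each ring as the same ether, so five ethers would have to be cleaved instead of three.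
- Aldol condensation to a bis(chalcone) followed by hydrogenation moves the cut one bond along and adds a reduction step.

The enolate cut makes the bond at an sp3 carbon under basic conditions in which rings A and B are inert, and it delivers the two ring oxygens already differentiated. The precursors are a symmetrically activated diacid and a commercial C8 building block. The forward step must deprotonate C6 and not C4, and must acylate on carbon and not on oxygen.

**7 ⇒ 4 + two of 5 (through 6).** The two acyl–nitrogen bonds are cut to the diacid 4 and two molecules of benzotriazole 5, one for each carboxyl group, with the bis(acid chloride) 6 as the transient activated form. The acyl azolide is preferred to 6 itself as the acyl donor because it is crystalline, can be purified, and is known to acylate lithium enolates on carbon, whereas acid chlorides give mixtures of O- and C-acylation. Nothing is asked of this step beyond the absence of Lewis acid, so that the 3-arylpropanoyl chloride does not cyclise.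

**4 ⇒ 3.** The two carboxyl groups are traced to methyl esters. The diester 3 is the form in which both halves are commercially available and in which the ether coupling is cleanest. Hydroxide at room temperature is all that is required.

**3 ⇒ 1 + 2.** The diaryl ether is cut at the bond between the ring-A carbon and the oxygen, giving the guaiacol-type phenol 1 and the arylboronic acid 2. Cutting on this side keeps the oxygen on ring B, where the commercial phenol 1 already has the ortho methoxy group that becomes the ring-B hydroxyl. The other C–O bond would require an aryl electrophile flanked by an alkoxy group. Both fragments are catalogue compounds that already carry their three-carbon arms. The forward reaction is a copper-mediated oxidative O-arylation at room temperature that must tolerate two methyl esters and an ortho-substituted phenol.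

## Roads not taken

**Alternative 1:** Ring B is not bought as an arene but assembled. Two ring-B bonds are cut, leading to the 4-aryloxy β-keto ester A1 (tert-butyl 4-[4-[3-(2,4-dimethoxyphenyl)-3-oxopropyl]phenoxy]-3-oxobutanoate), which already holds rings A and C and the ether oxygen, and to the enal A2 ((E)-6-(2,4-dimethoxyphenyl)-6-oxohex-2-enal), which holds ring D.
- Forward key step: pyrrolidine with benzoic acid activates A2 as its iminium ion and the doubly activated carbon of A1 adds to the β-carbon. The aryloxy-bearing carbon then condenses with the aldehyde, and TsOH removes the tert-butyl ester with loss of CO2. The product is the racemic cyclohexenone A3 (2-[4-[3-(2,4-dimethoxyphenyl)-3-oxopropyl]phenoxy]-5-[3-(2,4-dimethoxyphenyl)-3-oxopropyl]cyclohex-2-en-1-one).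
- Merits: the ether oxygen is introduced by plain O-alkylation of a phenol, so no metal-mediated diaryl ether coupling is needed, and the 1,2,4-pattern of ring B follows from the annulation itself. In this respect the road is cleaner than the Chan–Lam step chosen here.
- Weak points: both partners are multistep compounds. A3 carries a stereocentre that is made only to be destroyed. Ring B must still be dehydrogenated next to the same benzylic and α-keto methylenes that concern the chosen plan. The amine catalyst meets two aryl ketones and a ketone that can enolise to either side. Four methyl ethers remain to be cleaved.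
- Comparison: the step count would be roughly double. The chosen plan sets against the cleaner ether construction a commercial ring B and a single room-temperature coupling.

**Alternative 2:** Each resorcinol ring is cut across two bonds, giving the bis(ethynyl ketone) A4 (5-[4-[2-methoxy-4-(3-oxopent-4-yn-1-yl)phenoxy]phenyl]pent-1-yn-3-one) and two molecules of the diene A5 ((E)-1,3-dimethoxy-1-(trimethylsilyloxy)buta-1,3-diene).
- Forward key step: a twofold Diels–Alder reaction joins the nucleophilic CH2 terminus of A5 to each alkyne terminus and the ketene acetal carbon to the acyl-bearing alkyne carbon. Loss of methanol and desilylation then give the tri-O-methyl ether A6 of the target.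
- Merits: the rings arrive at the aromatic oxidation level, so there is no dehydrogenation step. The regiochemistry follows from the polarity of the diene. The ortho hydroxyls are free and three ethers remain, the same number as in the chosen route. A4 could be reached from diester 3 in a few steps, so the overall length is comparable. In freedom from any oxidant near the benzylic methylenes this road is better.
- Weak points: terminal ynones are strong Michael acceptors that polymerise and add any nucleophile present, and A4 has two of them. A5 is hydrolytically labile and must be made and used fresh. Conjugate addition without ring closure, or incomplete aromatisation at one of the two termini, would give mixtures that are hard to separate.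
- Comparison: the chosen plan sets against it bench-stable partners (commercial 8 and crystalline 7) and enolate chemistry whose by-products are easily removed.

**Alternative 3:** The two benzylic CH2–aryl bonds are cut, giving the dibromide A8 (4-bromo-1-(4-bromophenoxy)-2-methoxybenzene) and two molecules of the redox-active ester A7 ((1,3-dioxoisoindolin-2-yl) 4-(2,4-dimethoxyphenyl)-4-oxobutanoate).
- Forward key step: at a cathode, with NiCl2·glyme and 2,2'-bipyridine, A7 loses CO2 to a primary alkyl radical that nickel couples with each aryl bromide. The product is the penta-O-methyl ether A9 of the target.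
- Merits: this is the most convergent of the four plans. The aryl ketones are in place from the start, so no ring is built or aromatised and no oxidant is used. In convergence it is superior to the chosen plan.
- Weak points: both aryl bromides sit on electron-rich rings and add slowly to low-valent nickel. The coupling must succeed twice, so mono-coupled and hydrodehalogenated material is expected to accumulate. The aryl ketones of A7 and of the product can themselves be reduced at the cathode. Five methyl ethers must be cleaved at the end, and electrolysis equipment is required.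
- Comparison: the chosen plan sets against the higher convergence polar two-electron steps whose selectivity rests on well-understood kinetic enolate behaviour, and an end game with three ethers in place of five.

Key step: step 4

Remark on the chemistry: compound 10 is drawn and named as its bis-enol; in solution it will be a mixture of keto and enol tautomers, all of which converge on 11. Compounds 1, 2, 5 and 8 are taken to be catalogue materials. Steps 3 and 4 each build two molecules of the smaller partner (5 and 8) into one molecule of product; the second molecule is entered on the line "Reagents that add atoms" of that step.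

## Route

**Step 1**
Reactants: 1 methyl 3-(4-hydroxy-3-methoxyphenyl)propanoate; 2 [4-(3-methoxy-3-oxopropyl)phenyl]boronic acid
Product: 3 methyl 3-[3-methoxy-4-[4-(3-methoxy-3-oxopropyl)phenoxy]phenyl]propanoate
Conditions: 2 (2.0 equiv), Cu(OAc)2 (1.0 equiv), pyridine (5 equiv), 4 Å MS, CH2Cl2, air (drying tube), rt
Reagents that add atoms: none
Why: Chan–Lam O-arylation: the aryl group is transferred from boron to the divalent copper phenoxide, oxidation to trivalent copper is followed by C–O reductive elimination, and oxygen of the air returns the copper to the divalent state. The mild amine base at room temperature leaves both methyl esters intact, and the excess of 2 allows for protodeboronation and homocoupling.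

**Step 2**
Reactants: 3 methyl 3-[3-methoxy-4-[4-(3-methoxy-3-oxopropyl)phenoxy]phenyl]propanoate
Product: 4 3-[4-[4-(2-carboxyethyl)-2-methoxyphenoxy]phenyl]propanoic acid
Conditions: LiOH·H2O (6 equiv), THF/MeOH/H2O (3:1:1), rt; then 1 M HCl to pH 2
Reagents that add atoms: lithium hydroxide, [Li+].[OH-]
Why: Saponification of two unhindered methyl esters by acyl–oxygen cleavage. The diaryl ether and the aryl methyl ether are inert to hydroxide, and the diacid should precipitate on acidification.

**Step 3**
Reactants: 4 3-[4-[4-(2-carboxyethyl)-2-methoxyphenoxy]phenyl]propanoic acid; 5 1H-benzotriazole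
Product: 7 1-(1H-benzotriazol-1-yl)-3-[4-[4-[3-(1H-benzotriazol-1-yl)-3-oxopropyl]-2-methoxyphenoxy]phenyl]propan-1-one, via bis(acid chloride) 6 (not isolated)
Conditions: (COCl)2 (2.6 equiv), DMF (cat.), CH2Cl2, 0 °C → rt, concentrate; then 5 (2.4 equiv), Et3N (3 equiv), CH2Cl2, 0 °C → rt
Reagents that add atoms: 1H-benzotriazole (second molecule of 5), c1ccc2[nH]nnc2c1
Why: Acid chloride formation under Vilsmeier catalysis followed by N-acylation of benzotriazole at each of the two acyl chlorides, so that one molecule of 4 takes up two molecules of 5 and gives the bis(N1-acyl azolide), a neutral, crystalline and chromatography-stable acyl donor. No Lewis acid is present, so the 3-arylpropanoyl chloride should not close to an indanone.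

**Step 4**
Reactants: 7 1-(1H-benzotriazol-1-yl)-3-[4-[4-[3-(1H-benzotriazol-1-yl)-3-oxopropyl]-2-methoxyphenoxy]phenyl]propan-1-one; 8 3-ethoxycyclohex-2-en-1-one
Product: 10 1-(4-ethoxy-2-hydroxycyclohexa-1,3-dien-1-yl)-3-[4-[4-[3-(4-ethoxy-2-hydroxycyclohexa-1,3-dien-1-yl)-3-oxopropyl]-2-methoxyphenoxy]phenyl]propan-1-one, via lithium 5-ethoxycyclohexa-1,5-dien-1-olate 9 (not isolated)
Conditions: 8 (4.2 equiv) added to LiN(iPr)2 (4.4 equiv), THF, −78 °C, 45 min; then 7 (1.0 equiv) in THF, −78 → −20 °C; cold sat. aq NH4Cl
Reagents that add atoms: 3-ethoxycyclohex-2-en-1-one (second molecule of 8), CCOC1=CC(=O)CCC1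
Why: Lithium diisopropylamide, LiN(iPr)2, removes the C6 proton of 8 irreversibly at −78 °C and gives the cross-conjugated enolate 9, not the extended dienolate that forms from C4 under equilibrating conditions; this is the kinetic enolisation of a vinylogous ester used in Stork–Danheiser alkylations. The enolate carbon adds to each N-acyl carbonyl of 7 and the tetrahedral adduct expels benzotriazolide, a Claisen-type C-acylation of a ketone lithium enolate by an N-acylbenzotriazole, which is the closest known reaction type. Each new β-diketone is more acidic than 8 and is at once deprotonated by a second equivalent of 9, which is why just over four equivalents of enolate are used for the two acyl groups; the resulting chelated lithium diketonate is protected from a second acylation. No ring is closed and no stereocentre is carried on, because C6 is trigonal in the chelated enol and is aromatised in the next step. The step needs C6 over C4 deprotonation, which the amide base and low temperature secure, and C- over O-acylation, which the tightly bound lithium counter-ion in THF and the moderately reactive acyl azolide secure. It also needs both termini of 7 to react, so that two molecules of 8 are built into each molecule of 10, which the excess of 9 and the two identical, mutually remote acyl groups should ensure. The buffered cold work-up keeps the acid-labile vinylogous ethyl esters intact.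

**Step 5**
Reactants: 10 1-(4-ethoxy-2-hydroxycyclohexa-1,3-dien-1-yl)-3-[4-[4-[3-(4-ethoxy-2-hydroxycyclohexa-1,3-dien-1-yl)-3-oxopropyl]-2-methoxyphenoxy]phenyl]propan-1-one
Product: 11 1-(4-ethoxy-2-hydroxyphenyl)-3-[4-[4-[3-(4-ethoxy-2-hydroxyphenyl)-3-oxopropyl]-2-methoxyphenoxy]phenyl]propan-1-one
Conditions: DDQ (2.2 equiv), 1,4-dioxane, rt → 40 °C
Reagents that add atoms: none
Why: Quinone dehydrogenation of a cyclohexadiene to an arene: hydride abstraction from C5 of each dienol ring gives a cation delocalised onto both oxygen-bearing carbons, and proton loss from C4 then aromatises the ring. The gain in aromaticity makes these rings far better hydride donors than the benzylic or α-keto methylenes, so a small excess of DDQ at mild temperature should be selective.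

**Step 6**
Reactants: 11 1-(4-ethoxy-2-hydroxyphenyl)-3-[4-[4-[3-(4-ethoxy-2-hydroxyphenyl)-3-oxopropyl]-2-methoxyphenoxy]phenyl]propan-1-one
Product: 12 1-(2,4-dihydroxyphenyl)-3-[4-[4-[3-(2,4-dihydroxyphenyl)-3-oxopropyl]-2-hydroxyphenoxy]phenyl]propan-1-one
Conditions: BBr3 (10 equiv), CH2Cl2, −78 °C → rt; then MeOH, H2O
Reagents that add atoms: none
Why: Lewis acid-mediated cleavage of alkyl aryl ethers: BBr3 binds each ether oxygen and bromide displaces the ethyl or methyl group by SN2. The diaryl ether offers no sp3 carbon and should survive, and the aryl borates and the boron chelates of the ortho-hydroxy ketones are hydrolysed on work-up.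

## Compound list

1 | methyl 3-(4-hydroxy-3-methoxyphenyl)propanoate | COC(=O)CCc1ccc(O)c(OC)c1 | starting material
2 | [4-(3-methoxy-3-oxopropyl)phenyl]boronic acid | COC(=O)CCc1ccc(B(O)O)cc1 | starting material
3 | methyl 3-[3-methoxy-4-[4-(3-methoxy-3-oxopropyl)phenoxy]phenyl]propanoate | COC(=O)CCc1ccc(Oc2ccc(CCC(=O)OC)cc2OC)cc1 | intermediate
4 | 3-[4-[4-(2-carboxyethyl)-2-methoxyphenoxy]phenyl]propanoic acid | O=C(O)CCc1ccc(Oc2ccc(CCC(=O)O)cc2OC)cc1 | intermediate
5 | 1H-benzotriazole | c1ccc2[nH]nnc2c1 | starting material
6 | 3-[4-[4-(3-chloro-3-oxopropyl)-2-methoxyphenoxy]phenyl]propanoyl chloride | O=C(Cl)CCc1ccc(Oc2ccc(CCC(=O)Cl)cc2OC)cc1 | intermediate (not isolated)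
7 | 1-(1H-benzotriazol-1-yl)-3-[4-[4-[3-(1H-benzotriazol-1-yl)-3-oxopropyl]-2-methoxyphenoxy]phenyl]propan-1-one | O=C(CCc1ccc(Oc2ccc(CCC(=O)n3nnc4ccccc43)cc2OC)cc1)n1nnc2ccccc21 | intermediate
8 | 3-ethoxycyclohex-2-en-1-one | CCOC1=CC(=O)CCC1 | starting material
9 | lithium 5-ethoxycyclohexa-1,5-dien-1-olate | [Li+].[O-]C1=CCCC(OCC)=C1 | intermediate (not isolated)
10 | 1-(4-ethoxy-2-hydroxycyclohexa-1,3-dien-1-yl)-3-[4-[4-[3-(4-ethoxy-2-hydroxycyclohexa-1,3-dien-1-yl)-3-oxopropyl]-2-methoxyphenoxy]phenyl]propan-1-one (bis-enol of the bis(6-acyl-3-ethoxycyclohex-2-en-1-one)) | CCOC1=CC(O)=C(CC1)C(=O)CCc1ccc(Oc2ccc(CCC(=O)C3=C(O)C=C(OCC)CC3)cc2OC)cc1 | intermediate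
11 | 1-(4-ethoxy-2-hydroxyphenyl)-3-[4-[4-[3-(4-ethoxy-2-hydroxyphenyl)-3-oxopropyl]-2-methoxyphenoxy]phenyl]propan-1-one | CCOc1ccc(C(=O)CCc2ccc(Oc3ccc(CCC(=O)c4ccc(OCC)cc4O)cc3OC)cc2)c(O)c1 | intermediate
12 | 1-(2,4-dihydroxyphenyl)-3-[4-[4-[3-(2,4-dihydroxyphenyl)-3-oxopropyl]-2-hydroxyphenoxy]phenyl]propan-1-one | O=C(CCc1ccc(Oc2ccc(CCC(=O)c3ccc(O)cc3O)cc2O)cc1)c1ccc(O)cc1O | target

Total step count: 6. Longest linear sequence: 6 steps (1 → 3 → 4 → 7 → 10 → 11 → 12).

## Least certain steps

**Step 4 (key step).**
- Most likely failure: proton transfer quenches the enolate before both termini are acylated. The proton can come from the acidic product or from the α-methylene of the acyl azolide, and the reaction then stalls at the mono-acylated stage. O-acylation, or drift to the C4 dienolate as neutral 8 accumulates, may accompany this.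
- Fallback: it sets out from diester 3 and makes the same two bonds by aldol addition, in which neither problem can arise. Reduction of 3 with iBu2AlH (toluene, −78 °C) would give the dialdehyde 3-[4-[2-methoxy-4-(3-oxopropyl)phenoxy]phenyl]propanal F1. Addition of enolate 9 (2.2 equiv, THF, −78 °C) to F1 would give the bis(β-hydroxy ketone) 3-ethoxy-6-[3-[4-[4-[3-(4-ethoxy-2-oxocyclohex-3-en-1-yl)-3-hydroxypropyl]-2-methoxyphenoxy]phenyl]-1-hydroxypropyl]cyclohex-2-en-1-one F2 as a mixture of diastereomers. Dess–Martin periodinane (NaHCO3, CH2Cl2, rt) would oxidise both carbinols and rejoin the route at 10.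

**Step 5.**
- Most likely failure: competing hydride abstraction from the electron-rich benzylic methylenes, or dehydrogenation of the propanone arms towards chalcones, if the ring aromatisation is slower than expected. Aromatisation of only one of the two rings is also possible.
- Fallback: it sets out from 10 and replaces hydride abstraction by a selenoxide elimination. PhSeCl and pyridine (CH2Cl2, 0 °C) would selenenylate the carbon between the two carbonyls and give the bis(selenide) 3-ethoxy-6-(phenylselanyl)-6-[3-[4-[4-[3-[4-ethoxy-2-oxo-1-(phenylselanyl)cyclohex-3-en-1-yl]-3-oxopropyl]-2-methoxyphenoxy]phenyl]propanoyl]cyclohex-2-en-1-one F3. Oxidation with H2O2 (CH2Cl2, 0 °C → rt) and syn-elimination towards C5 would give the cross-conjugated dienone, which tautomerises to the phenol and rejoins the route at 11.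

**Step 1.**
- Most likely failure: consumption of the boronic acid by protodeboronation, oxidation or homocoupling faster than C–O bond formation with the ortho-substituted phenol, leaving 1 unconverted.
- Fallback: it sets out from 1 and builds the ether by nucleophilic aromatic substitution on an activated ring. Phenol 1 and 4-fluorobenzaldehyde (K2CO3, DMF, 100 °C) would give methyl 3-[4-(4-formylphenoxy)-3-methoxyphenyl]propanoate F4. Horner–Wadsworth–Emmons olefination with trimethyl phosphonoacetate (NaH, THF, 0 °C) would give methyl (E)-3-[4-[2-methoxy-4-(3-methoxy-3-oxopropyl)phenoxy]phenyl]prop-2-enoate F5. Hydrogenation (H2, Pd/C, EtOAc, rt) would rejoin the route at 3.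

**Step 6.**
- Most likely failure: incomplete cleavage of the two ethyl ethers, because the boron-chelated ketone para to each of them lowers the basicity of the ether oxygen. Forcing the reaction risks Lewis acid-promoted condensation of the polyphenolic ketone.
- Fallback: it sets out from 7 and carries the para oxygens as benzyl ethers, removed by hydrogenolysis and not by ether cleavage.
  - 3-(Benzyloxy)cyclohex-2-en-1-one F6 (from cyclohexane-1,3-dione and benzyl alcohol, TsOH, toluene, reflux with removal of water) would be converted by LiN(iPr)2 (THF, −78 °C) into lithium 5-(benzyloxy)cyclohexa-1,5-dien-1-olate F7.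
  - Acylation of F7 by 7 as in step 4 would give 1-[4-(benzyloxy)-2-hydroxycyclohexa-1,3-dien-1-yl]-3-[4-[4-[3-[4-(benzyloxy)-2-hydroxycyclohexa-1,3-dien-1-yl]-3-oxopropyl]-2-methoxyphenoxy]phenyl]propan-1-one F8.
  - DDQ as in step 5 would give 1-[4-(benzyloxy)-2-hydroxyphenyl]-3-[4-[4-[3-[4-(benzyloxy)-2-hydroxyphenyl]-3-oxopropyl]-2-methoxyphenoxy]phenyl]propan-1-one F9.
  - Hydrogenolysis (H2, 1 atm, Pd/C, EtOAc/MeOH, rt) would give the ring-B methyl ether 1-(2,4-dihydroxyphenyl)-3-[4-[4-[3-(2,4-dihydroxyphenyl)-3-oxopropyl]-2-methoxyphenoxy]phenyl]propan-1-one F10.
  - BBr3 (CH2Cl2, −78 → 0 °C) then has to cleave only the one methyl ether, which has no carbonyl on its ring, and rejoins the route at 12.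

## Further compounds

F1 | step 4 | 3-[4-[2-methoxy-4-(3-oxopropyl)phenoxy]phenyl]propanal | O=CCCc1ccc(Oc2ccc(CCC=O)cc2OC)cc1
F2 | step 4 | 3-ethoxy-6-[3-[4-[4-[3-(4-ethoxy-2-oxocyclohex-3-en-1-yl)-3-hydroxypropyl]-2-methoxyphenoxy]phenyl]-1-hydroxypropyl]cyclohex-2-en-1-one (mixture of diastereomers) | CCOC1=CC(=O)C(CC1)C(O)CCc1ccc(Oc2ccc(CCC(O)C3CCC(OCC)=CC3=O)cc2OC)cc1
F3 | step 5 | 3-ethoxy-6-(phenylselanyl)-6-[3-[4-[4-[3-[4-ethoxy-2-oxo-1-(phenylselanyl)cyclohex-3-en-1-yl]-3-oxopropyl]-2-methoxyphenoxy]phenyl]propanoyl]cyclohex-2-en-1-one (mixture of diastereomers) | CCOC1=CC(=O)C(CC1)([Se]c1ccccc1)C(=O)CCc1ccc(Oc2ccc(CCC(=O)C3([Se]c4ccccc4)CCC(OCC)=CC3=O)cc2OC)cc1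
F4 | step 1 | methyl 3-[4-(4-formylphenoxy)-3-methoxyphenyl]propanoate | COC(=O)CCc1ccc(Oc2ccc(C=O)cc2)c(OC)c1
F5 | step 1 | methyl (E)-3-[4-[2-methoxy-4-(3-methoxy-3-oxopropyl)phenoxy]phenyl]prop-2-enoate | COC(=O)/C=C/c1ccc(Oc2ccc(CCC(=O)OC)cc2OC)cc1
F6 | step 6 | 3-(benzyloxy)cyclohex-2-en-1-one | O=C1C=C(OCc2ccccc2)CCC1
F7 | step 6 | lithium 5-(benzyloxy)cyclohexa-1,5-dien-1-olate | [Li+].[O-]C1=CCCC(OCc2ccccc2)=C1
F8 | step 6 | 1-[4-(benzyloxy)-2-hydroxycyclohexa-1,3-dien-1-yl]-3-[4-[4-[3-[4-(benzyloxy)-2-hydroxycyclohexa-1,3-dien-1-yl]-3-oxopropyl]-2-methoxyphenoxy]phenyl]propan-1-one | O=C(CCc1ccc(Oc2ccc(CCC(=O)C3=C(O)C=C(OCc4ccccc4)CC3)cc2OC)cc1)C1=C(O)C=C(OCc2ccccc2)CC1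
F9 | step 6 | 1-[4-(benzyloxy)-2-hydroxyphenyl]-3-[4-[4-[3-[4-(benzyloxy)-2-hydroxyphenyl]-3-oxopropyl]-2-methoxyphenoxy]phenyl]propan-1-one | O=C(CCc1ccc(Oc2ccc(CCC(=O)c3ccc(OCc4ccccc4)cc3O)cc2OC)cc1)c1ccc(OCc2ccccc2)cc1O
F10 | step 6 | 1-(2,4-dihydroxyphenyl)-3-[4-[4-[3-(2,4-dihydroxyphenyl)-3-oxopropyl]-2-methoxyphenoxy]phenyl]propan-1-one | O=C(CCc1ccc(Oc2ccc(CCC(=O)c3ccc(O)cc3O)cc2OC)cc1)c1ccc(O)cc1O
A1 | alternative 1 | tert-butyl 4-[4-[3-(2,4-dimethoxyphenyl)-3-oxopropyl]phenoxy]-3-oxobutanoate | COc1ccc(C(=O)CCc2ccc(OCC(=O)CC(=O)OC(C)(C)C)cc2)c(OC)c1
A2 | alternative 1 | (E)-6-(2,4-dimethoxyphenyl)-6-oxohex-2-enal | COc1ccc(C(=O)CC/C=C/C=O)c(OC)c1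
A3 | alternative 1 | racemic 2-[4-[3-(2,4-dimethoxyphenyl)-3-oxopropyl]phenoxy]-5-[3-(2,4-dimethoxyphenyl)-3-oxopropyl]cyclohex-2-en-1-one | O=C1CC(CCC(=O)c2ccc(OC)cc2OC)CC=C1Oc1ccc(CCC(=O)c2ccc(OC)cc2OC)cc1
A4 | alternative 2 | 5-[4-[2-methoxy-4-(3-oxopent-4-yn-1-yl)phenoxy]phenyl]pent-1-yn-3-one | C#CC(=O)CCc1ccc(Oc2ccc(CCC(=O)C#C)cc2OC)cc1
A5 | alternative 2 | (E)-1,3-dimethoxy-1-(trimethylsilyloxy)buta-1,3-diene | C=C(OC)/C=C(\OC)O[Si](C)(C)C
A6 | alternative 2 | 1-(2-hydroxy-4-methoxyphenyl)-3-[4-[4-[3-(2-hydroxy-4-methoxyphenyl)-3-oxopropyl]-2-methoxyphenoxy]phenyl]propan-1-one | COc1ccc(C(=O)CCc2ccc(Oc3ccc(CCC(=O)c4ccc(OC)cc4O)cc3OC)cc2)c(O)c1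
A7 | alternative 3 | (1,3-dioxoisoindolin-2-yl) 4-(2,4-dimethoxyphenyl)-4-oxobutanoate | COc1ccc(C(=O)CCC(=O)ON2C(=O)c3ccccc3C2=O)c(OC)c1
A8 | alternative 3 | 4-bromo-1-(4-bromophenoxy)-2-methoxybenzene | COc1cc(Br)ccc1Oc1ccc(Br)cc1
A9 | alternative 3 | 1-(2,4-dimethoxyphenyl)-3-[4-[4-[3-(2,4-dimethoxyphenyl)-3-oxopropyl]-2-methoxyphenoxy]phenyl]propan-1-one | COc1ccc(C(=O)CCc2ccc(Oc3ccc(CCC(=O)c4ccc(OC)cc4OC)cc3OC)cc2)c(OC)c1
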